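All runs are simulated with constants of no real substance, and the scatter is random.

What stands unaccounted for in the noon run at 8.00 min is a leftover: chains hold 66.0%, free monomer 0.1%, and 33.9% of the charge is neither, against 35.8% at 3.00 min, so I see no sign of it returning to chains.

| flask | free monomer | initiator | remark | time |
|---|---|---|---|---|
| noon | 0.050 M | 0.10 mM | run made earlier |  |
| spring | 0.050 M | 0.050 mM | run made earlier |  |
| dawn | 0.050 M | 0.20 mM | run made earlier |  |
| blue | 0.050 M | 0.10 mM | a single well-mixed tank run continuously and read at steady state, 8.0 min in it on average |  |
| teal | 0.050 M | 0.10 mM | a closed flask charged with all of it at once and left for 8.0 min | 8.0 min |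
| red | 0.050 M (fed, over 6.40 min) | 0.10 mM | a stirred flask in which free monomer is dosed at a steady rate over 6.40 min without added volume, worked up at 8.0 min | 8.0 min |
| violet | 0.050 M | 0.10 mM | plug flow through a tube for 8.0 min, no back-mixing | 8.0 min |

| run | time / min | monomer in chains / % | free monomer / % |
|---|---|---|---|
| noon | 0.667 | 43.4 | 27.5 |
| noon | 1.33 | 55.3 | 11.3 |
| noon | 3.00 | 64.2 | 0 |
| noon | 8.00 | 66.0 | 0.1 |
| spring | 1.50 | 48.2 | 13.4 |
| spring | 3.00 | 52.6 | 4.7 |
| spring | 5.00 | 55.2 | 2.2 |
| spring | 6.00 | 58.0 | 1.0 |
| dawn | 0.833 | 60.2 | 15.5 |
| dawn | 2.50 | 72.6 | 1.1 |
| dawn | 4.00 | 71.8 | 0.2 |
| dawn | 6.00 | 71.4 | 0.2 |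

(each reading ± 1 percentage point)

- percentages count the free monomer that a species holds: one homo dimer counts as two
- the stated concentrations are those of everything mixed, before any reaction; amounts are the same in each set-up
- candidate steps: initiator -> 2 initiating radical; free monomer + initiating radical -> growing radical + monomer in chains; free monomer + growing radical -> monomer in chains + growing radical; 2 growing radical -> dead chain; free monomer <-> dormant form; 2 free monomer -> homo dimer
- the feed brings no volume worth counting
- the earlier runs were made in a closed, stirred flask

- the set-up with the highest amount of monomer in chains at the outlet or at the end, in percent of the free monomer put in ("none" if the first two lie within 2 percentage points) (blue / teal / red / violet / none)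
- amount of monomer in chains at the outlet or at the end, in percent of the free monomer put in, blue
- amount of monomer in chains at the outlet or at the end, in percent of the free monomer put in, teal
- amount of monomer in chains at the outlet or at the end, in percent of the free monomer put in, red
- amount of monomer in chains at the outlet or at the end, in percent of the free monomer put in, violet

I read the leftover as homo dimer, a loss second order in free monomer set against growth first order in it. If x is free monomer as a fraction of the charge, chains take a share 1/(1+Dx) of what reacts at any moment, and a closed flask ends at ln(1+D)/D. The symmetric case, D = 1, gives 69.3%. The noon plateau lies below that, and one step along the slope from the symmetric point gives D = 1.17. This D, the rate of loss over the rate of growth at full charge (a selectivity factor), is a reading from the noon plateau, an average over that closed run, and it is what I carry.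

Teal and violet take the whole charge at once, as noon did, so the noon plateau of 66.0% is my floor and my value for both. The plain ceiling is 100%, reached at x near zero. To tighten it I read the growth constant b from the noon run's second interval as 0.925 /min. Matching red's feed to consumption then puts x at 14.4% during the feed, where chains take 85.5% of what reacts. Adding the rundown from the end of the feed to 8.0 min, with D and b held at their noon values, gives my upper figure for red, 83.7% of the charge. The same balance for the blue tank gives 79.3% of the charge, lower by 4.4 percentage points, so I commit to red on these two like figures, both reckoned from the noon run.

The forecast gives blue 77%, teal 66%, red 82%, violet 66% and names red as best, since "dosing keeps x ≈ 0.12–0.15, favouring first-order growth over dimerisation". Its red lies inside my bracket, below my upper figure and above my floor.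

The flask gives blue 68.4%, teal 65.8%, red 72.0%, violet 65.8%, and red is best.

    initiator → 2 initiating radical (k = 0.00415 /s)
    free monomer + initiating radical → growing radical + monomer in chains (k = 4.25 × 10⁶ /M/s)
    free monomer + growing radical → monomer in chains + growing radical, rate k3*[growing radical]*[free monomer] (k = 5.00 × 10⁵ /M/s)
    2 growing radical → dead chain (k = 2.40 × 10⁸ /M/s)
    free monomer ⇌ dormant form (K = 1.60, k = 0.00141 /s)
    2 free monomer → homo dimer (k = 0.211 /M/s)

At the end of its feed, at 6.40 min, red holds 17.1% free monomer, above my 14.4%, and with its growing radical at 1.87 × 10⁻⁸ M the constants put D at that moment at 2.25, above the noon reading of 1.17, so chains take 72.2% of what reacts there. The neighbouring flask is violet with 0.013 M of free monomer, so D scales with the charge to 0.305, and ln(1+D)/D gives 87.3%. That flask ends at 84.3% in chains, with 11.0% as homo dimer.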